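Assumption: drimane-type numbering is used (C4 = quaternary carbon carrying the 4-methylpent-3-enyl arm, C5/C10 = ring fusion, C9 = carbon carrying CH2Ar). The SMILES decodes to 4α(equatorial)-CH3, 4β(axial)-homoprenyl, 5α-H, 9α-H, 10β-CH3, which is (1S,4aS,5R,8aS).

## Retrosynthetic overview
1. C11–aryl bond: B-alkyl Suzuki coupling of the 9-BBN adduct of exocyclic diene 16 with iodoarene 17. α-Face hydroboration sets C9.
2. Diene 16 comes from the C9 ketone by Peterson olefination. The β-hydroxysilane stage also removes the enone acceptor before the radical step.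
3. Ring A is the only ring built (ring B is the carvone ring, the arene is bought). C2–C3 and C4–CH3 form together in a visible-light 6-endo radical cyclisation/SH2 methylation of bromide 13, which sets C4.
4. C10 quaternary centre: MeI, then BrCH2CH2OTf, on the α'-enolate, entering anti to the C5 arm.
5. Homoprenyl arm: ene chlorination, allyl–allyl Stille coupling and cross-metathesis on (R)-carvone. C5 is bought.

## Route

**Step 1**
Reactants: 1 (R)-(–)-carvone; 2 calcium hypochlorite
Product: 3 (5R)-5-(3-chloroprop-1-en-2-yl)-2-methylcyclohex-2-en-1-one (10-chlorocarvone)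
Conditions: Ca(OCl)2, CO2(s), CH2Cl2/H2O, 0 °C
Reagents that add atoms: calcium hypochlorite, [Ca+2].[O-]Cl.[O-]Cl
Why: Ene-type allylic chlorination by HOCl attacks only the electron-rich 1,1-disubstituted alkene (the enone C=C is deactivated) and regenerates a 2-substituted allyl unit, leaving C5 untouched.

**Step 2**
Reactants: 3; 4 allyltributylstannane
Product: 5 (5R)-5-(hexa-1,5-dien-2-yl)-2-methylcyclohex-2-en-1-one
Conditions: Pd2(dba)3 (2.5 mol %), AsPh3 (10 mol %), THF, 50 °C
Reagents that add atoms: allyltributylstannane, C=CC[Sn](CCCC)(CCCC)CCCC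
Why: In this Stille allyl–allyl cross-coupling both allyl partners have degenerate termini, so no regioisomers are possible, and the neutral conditions tolerate the enone.

**Step 3**
Reactants: 5; 6 2-methyl-2-butene
Product: 7 (5R)-2-methyl-5-(6-methylhepta-1,5-dien-2-yl)cyclohex-2-en-1-one
Conditions: Grubbs II (3 mol %), 2-methyl-2-butene/CH2Cl2, 40 °C, sealed tube
Reagents that add atoms: 2-methyl-2-butene, CC=C(C)C
Why: In olefin cross-metathesis only the monosubstituted (type I) alkene turns over, giving the isopropylidene terminus, while the 1,1-disubstituted alkene and the enone are spectators.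

**Step 4**
Reactants: 7; 8 iodomethane
Product: 9 (5R,6RS)-2,6-dimethyl-5-(6-methylhepta-1,5-dien-2-yl)cyclohex-2-en-1-one (C6 epimers; both give the same enolate in step 5)
Conditions: LDA, THF, –78 °C; MeI, –78 → 0 °C
Reagents that add atoms: iodomethane, CI
Why: Kinetic α'-deprotonation gives the cross-conjugated enolate, and enolate alkylation installs the future C10 methyl.

**Step 5**
Reactants: 9; 10 2-bromoethyl trifluoromethanesulfonate
Product: 11 (5S,6S)-6-(2-bromoethyl)-2,6-dimethyl-5-(6-methylhepta-1,5-dien-2-yl)cyclohex-2-en-1-one (CH2CH2Br trans to the C5 arm, CH3 cis to it)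
Conditions: LDA, THF (no HMPA/DMPU), –78 °C; 10, –78 → –20 °C
Reagents that add atoms: 2-bromoethyl triflate, BrCCOS(=O)(=O)C(F)(F)F
Why: In this enolate alkylation of the tetrasubstituted lithium enolate the triflate leaves selectively over bromide, and the electrophile enters anti to the bulky C5 substituent, so the bought C5 centre sets the C10 quaternary centre.

**Step 6**
Reactants: 11; 12 (trimethylsilyl)methylmagnesium chloride
Product: 13 (1S,5S,6S)-6-(2-bromoethyl)-2,6-dimethyl-5-(6-methylhepta-1,5-dien-2-yl)-1-[(trimethylsilyl)methyl]cyclohex-2-en-1-ol (carbinol configuration is inconsequential, since it is destroyed in step 8)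
Conditions: CeCl3, TMSCH2MgCl, THF, –78 → 0 °C; cold aq NH4Cl; Et3N-washed SiO2
Reagents that add atoms: TMSCH2MgCl, C[Si](C)(C)C[Mg]Cl
Why: Non-basic organocerium 1,2-addition (the first half of a Peterson olefination) works on the hindered ketone without touching the C–Br bond, introduces C11, and removes the enone that would otherwise capture the radicals of step 7.

**Step 7 (key step)**
Reactants: 13; 14 N-acetoxyphthalimide
Product: 15 (1S,4aS,5R,8aS)-2,5,8a-trimethyl-5-(4-methylpent-3-en-1-yl)-1-[(trimethylsilyl)methyl]-1,4,4a,5,6,7,8,8a-octahydronaphthalen-1-ol (trans-decalin; new CH3 equatorial/α, homoprenyl axial/β)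
Conditions: 14 (2 equiv), (Me3Si)3SiNH(1-adamantyl) (1.5 equiv), 4CzIPN (2 mol %), Fe(OEP)Cl (10 mol %), K3PO4, acetone (0.02 M), 450 nm LEDs, 25 °C
Reagents that add atoms: N-acetoxyphthalimide (CH3 donor), CC(=O)ON1C(=O)c2ccccc2C1=O
Why: Proposed new method: ring-closing alkene carbomethylation by radical sorting, in which the photo-oxidised aminosilane gives a silyl radical that abstracts Br from 13, the primary C2 radical closes 6-endo-trig onto the CH2 terminus of the 1,1-disubstituted alkene through the conformer with both arms equatorial (5-exo would form a strained trans-hydrindane at a fully substituted carbon), the reduced photocatalyst fragments 14 to CH3•, which is stored as CH3–Fe(III)(OEP), and the ring-bound tertiary C4 radical, too hindered to bind iron, takes that methyl by SH2 from the open α face because the β face is blocked 1,3-diaxially by the C10 methyl, giving equatorial CH3 and the axial homoprenyl arm (5R); the closest known reaction types are iron-porphyrin SH2 tertiary/primary radical cross-coupling and intermolecular alkene dialkylation by triple radical sorting, neither of which has been shown as a ring-closing, diastereoselective cascade.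

**Step 8**
Reactants: 15
Product: 16 (4aS,5R,8aS)-2,5,8a-trimethyl-1-methylidene-5-(4-methylpent-3-en-1-yl)-1,4,4a,5,6,7,8,8a-octahydronaphthalene
Conditions: KH, THF, 0 °C → rt
Reagents that add atoms: none
Why: Base-induced Peterson syn-elimination of Me3SiO– is regiospecific, so only the exocyclic C9=C11 alkene forms and no stereocentre is touched.

**Step 9**
Reactants: 16; 17 4-hydroxy-3-iodobenzoic acid
Product: 18 jaspic acid
Conditions: 9-BBN-H (1.2 equiv), THF, 0 → 40 °C; then 17 (pre-dissolved with Cs2CO3, 4 equiv, in DMF/H2O), Pd(dppf)Cl2 (5 mol %), AsPh3, 50 °C; dilute HCl work-up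
Reagents that add atoms: 4-hydroxy-3-iodobenzoic acid, OC(=O)c1ccc(O)c(I)c1
Why: Hydroboration followed by B-alkyl Suzuki–Miyaura coupling, in which 9-BBN adds only to the 1,1-disubstituted alkene with B on C11 and H delivered to C9 from the α face (the β face is screened by the axial C10 methyl, as in drima-7,9(11)-diene → drimenol), giving 9α-H (1S), and the primary alkylborane then couples with the aryl iodide used as its dianion, so no protecting groups are needed.

## Compound list
1 | (R)-(–)-carvone | O=C1C(C)=CC[C@@H](C(C)=C)C1 | starting material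
2 | calcium hypochlorite | [Ca+2].[O-]Cl.[O-]Cl | starting material
3 | (5R)-5-(3-chloroprop-1-en-2-yl)-2-methylcyclohex-2-en-1-one | O=C1C(C)=CC[C@@H](C(=C)CCl)C1 | intermediate
4 | allyltributylstannane | C=CC[Sn](CCCC)(CCCC)CCCC | starting material
5 | (5R)-5-(hexa-1,5-dien-2-yl)-2-methylcyclohex-2-en-1-one | O=C1C(C)=CC[C@@H](C(=C)CCC=C)C1 | intermediate
6 | 2-methyl-2-butene | CC=C(C)C | starting material
7 | (5R)-2-methyl-5-(6-methylhepta-1,5-dien-2-yl)cyclohex-2-en-1-one | O=C1C(C)=CC[C@@H](C(=C)CCC=C(C)C)C1 | intermediate
8 | iodomethane | CI | starting material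
9 | (5R,6RS)-2,6-dimethyl-5-(6-methylhepta-1,5-dien-2-yl)cyclohex-2-en-1-one | O=C1C(C)=CC[C@@H](C(=C)CCC=C(C)C)C1C | intermediate
10 | 2-bromoethyl trifluoromethanesulfonate | BrCCOS(=O)(=O)C(F)(F)F | starting material
11 | (5S,6S)-6-(2-bromoethyl)-2,6-dimethyl-5-(6-methylhepta-1,5-dien-2-yl)cyclohex-2-en-1-one | O=C1C(C)=CC[C@@H](C(=C)CCC=C(C)C)[C@]1(C)CCBr | intermediate
12 | (trimethylsilyl)methylmagnesium chloride | C[Si](C)(C)C[Mg]Cl | starting material
13 | (1S,5S,6S)-6-(2-bromoethyl)-2,6-dimethyl-5-(6-methylhepta-1,5-dien-2-yl)-1-[(trimethylsilyl)methyl]cyclohex-2-en-1-ol | O[C@@]1(C[Si](C)(C)C)C(C)=CC[C@@H](C(=C)CCC=C(C)C)[C@]1(C)CCBr | intermediate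
14 | N-acetoxyphthalimide | CC(=O)ON1C(=O)c2ccccc2C1=O | starting material
15 | (1S,4aS,5R,8aS)-2,5,8a-trimethyl-5-(4-methylpent-3-en-1-yl)-1-[(trimethylsilyl)methyl]-1,4,4a,5,6,7,8,8a-octahydronaphthalen-1-ol | CC(C)=CCC[C@@]1(C)CCC[C@]2(C)[C@](O)(C[Si](C)(C)C)C(C)=CC[C@@H]12 | intermediate
16 | (4aS,5R,8aS)-2,5,8a-trimethyl-1-methylidene-5-(4-methylpent-3-en-1-yl)-1,4,4a,5,6,7,8,8a-octahydronaphthalene | CC(C)=CCC[C@@]1(C)CCC[C@]2(C)C(=C)C(C)=CC[C@@H]12 | intermediate
17 | 4-hydroxy-3-iodobenzoic acid | OC(=O)c1ccc(O)c(I)c1 | starting material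
18 | jaspic acid, 4-hydroxy-3-{[(1S,4aS,5R,8aS)-2,5,8a-trimethyl-5-(4-methylpent-3-en-1-yl)-1,4,4a,5,6,7,8,8a-octahydronaphthalen-1-yl]methyl}benzoic acid | CC(C)=CCC[C@@]1(C)CCC[C@]2(C)[C@@H](Cc3cc(C(=O)O)ccc3O)C(C)=CC[C@@H]12 | target

## Step count
Total steps: 9. Longest linear sequence: 9.

## Steps most likely to fail
1. **Step 7 (new cascade).**
   - Risks: iron may capture the primary C2 radical before it cyclises. 5-exo closure may leak through. The long-lived C4 radical may undergo allylic H-abstraction.
   - Fallback (known chemistry only): set C4 by enolate methylation instead.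
     - Oxidise the CH2Cl arm of 3 to the 2-substituted acrylate.
     - After the two C10 alkylations, close ring A by a polarity-matched 6-endo Giese cyclisation of the bromoethyl radical onto the acrylate.
     - Methylate the exocyclic ester enolate with LDA/MeI. Equatorial attack gives the axial ester and equatorial methyl, the classical podocarpate outcome.
     - Grow the axial ester into the arm by DIBAL reduction, Wittig methylenation, then 9-BBN/Suzuki coupling with 1-bromo-2-methylpropene.
2. **Step 5 (triflate alkylation).**
   - Risks: O-alkylation, or E2 elimination to vinyl bromide.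
   - Fallback:
     - C-alkylate with methyl bromoacetate.
     - Reduce with LiAlH4, which takes the ester to the primary alcohol and the enone to the allylic alcohol. The allylic alcohol then serves as the enone mask.
     - Convert the primary OH to bromide by the Appel reaction and run the radical step.
     - Re-oxidise C9–OH and methylenate by Peterson olefination (+2 steps).
3. **Step 9 (hindered B-alkyl transfer to an unprotected iodoarene).**
   - Fallback:
     - Oxidise the borane (H2O2/NaOH) to the drimenol-type primary alcohol and convert it to the aldehyde.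
     - Add the aryllithium from a MOM-protected 3-bromo-4-hydroxybenzoate surrogate.
     - Remove the benzylic OH by Barton–McCombie deoxygenation and deprotect.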